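**Retrosynthetic overview**
- The cage is opened at its ketal and hemiketal to three pieces: an (S)-2-hydroxyoctanoic acid-derived dioxolanyl cation (C8, temporary acetonide), a 3-vinyl-4-silyloxy-6-methylpyran-2-one, and cyclohexane-1,3-dione.
- Key disconnections, both made in one flask: the CH2–CH(O) bond (vinyl terminus to the dioxolanyl cation) and the CH(pyranone)–CH(ring fusion) bond (Michael addition of the dione C2).
- Enabling feature: the pyran-2-one ring's O–C4=C3 enol unit, extended by the C3 vinyl group, makes the vinyl CH2 nucleophilic. After that carbon has bonded and silicon has left, the same unit is a 3-alkylidene-pyran-2,4-dione whose exocyclic CH accepts C2 of the cyclohexane-1,3-dione ring, the carbon between the future ketal and hemiketal carbons.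
- Ring order: pyranone and carbocycle are bought; a temporary acetonide steers the new C–O stereocentre and is removed in step 7. Step 7 then closes the tetrahydropyran and dioxolane of the 6,8-dioxabicyclo[3.2.1]octane ketal and the dihydropyran hemiketal ring. The secondary hydroxyl is installed last.

Key step: step 6

Remark: the cis-fused ketal–hemiketal cage of the target is assumed to be the thermodynamically preferred closed form of its open hydroxy-ketone/diol form, as expected for a hemiketal natural product; the centres set in step 7 rely on this.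

**Step 1**
Reactants: 1 (S)-2-hydroxyoctanoic acid
Product: 2 (5S)-5-hexyl-2,2-dimethyl-1,3-dioxolan-4-one
Conditions: 2,2-dimethoxypropane, TsOH·H2O (cat.), acetone, rt
Reagents that add atoms: 2,2-dimethoxypropane, COC(C)(C)OC
Why: acid-catalysed acetal exchange of an α-hydroxy acid to its acetonide dioxolanone is routine and does not touch the stereocentre.

**Step 2**
Reactants: 2 (5S)-5-hexyl-2,2-dimethyl-1,3-dioxolan-4-one
Product: 4 (5S)-5-hexyl-2,2-dimethyl-1,3-dioxolan-4-yl acetate (both C4 epimers), via aluminium lactolate 3 (not isolated)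
Conditions: DIBAL-H, CH2Cl2, −78 °C; then pyridine, DMAP, Ac2O, −78 → 0 °C
Reagents that add atoms: acetic anhydride, CC(=O)OC(C)=O
Why: reductive acetylation (lactone to aluminium lactolate, acylated in situ) should give the α-acetoxy acetal, whose C4 epimer mixture is irrelevant because this carbon is ionised in step 6.

**Step 3**
Reactants: 5 4-hydroxy-6-methyl-2H-pyran-2-one
Product: 6 3-bromo-4-hydroxy-6-methyl-2H-pyran-2-one
Conditions: NBS, MeCN, 0 °C → rt
Reagents that add atoms: N-bromosuccinimide, O=C1CCC(=O)N1Br
Why: electrophilic bromination should occur at C3, the enol carbon flanked by the 4-hydroxyl and the lactone carbonyl and the most nucleophilic ring position.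

**Step 4**
Reactants: 6 3-bromo-4-hydroxy-6-methyl-2H-pyran-2-one
Product: 7 3-bromo-4-[(tert-butyldimethylsilyl)oxy]-6-methyl-2H-pyran-2-one
Conditions: TBSCl, Et3N, CH2Cl2, 0 °C
Reagents that add atoms: tert-butyldimethylsilyl chloride, CC(C)(C)[Si](C)(C)Cl
Why: O-silylation of the acidic vinylogous acid is straightforward and installs the group that later turns the pyranone into a silyl dienol ether.

**Step 5**
Reactants: 7 3-bromo-4-[(tert-butyldimethylsilyl)oxy]-6-methyl-2H-pyran-2-one; 8 tributyl(vinyl)stannane
Product: 9 4-[(tert-butyldimethylsilyl)oxy]-3-ethenyl-6-methyl-2H-pyran-2-one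
Conditions: Pd2(dba)3 (cat.), P(2-furyl)3, toluene, 80 °C
Reagents that add atoms: none
Why: Stille coupling of a 3-bromopyran-2-one under anhydrous, base-free conditions should deliver the vinyl group while sparing the silyl vinylogous ester.

**Step 6**
Reactants: 4 (5S)-5-hexyl-2,2-dimethyl-1,3-dioxolan-4-yl acetate; 9 4-[(tert-butyldimethylsilyl)oxy]-3-ethenyl-6-methyl-2H-pyran-2-one; 10 cyclohexane-1,3-dione
Product: 12 3-{(1RS)-2-[(4S,5S)-5-hexyl-2,2-dimethyl-1,3-dioxolan-4-yl]-1-(2-hydroxy-6-oxocyclohex-1-en-1-yl)ethyl}-4-hydroxy-6-methyl-2H-pyran-2-one, via alkylidene-pyrandione 11 (not isolated)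
Conditions: 4 (1.2 equiv), 9, TMSOTf (10 mol %), CH2Cl2, −78 °C; then 10, pyridine (0.3 equiv), THF, −78 °C → rt
Reagents that add atoms: none
Why: Proposed new method: TMSOTf should ionise acetate 4 to a 1,3-dioxolan-4-ylium ion, which is attacked by the terminal vinyl CH2 of 9 (the vinylogous carbon of the silyl dienol ether O–C4=C3–CH=CH2; C3 is fully substituted, so only this position can react), and the resulting O-silyl oxocarbenium ion passes its silyl group to acetate and becomes the 3-alkylidene-pyran-2,4-dione 11, to whose exocyclic carbon the pyridine-buffered dione 10 then adds through C2 (Michael addition). The closest known reaction types are vinylogous Mukaiyama additions of silyl dienol ethers to oxocarbenium ions generated from α-acetoxy acetals, and the Michael half of Knoevenagel–Michael bis-adduct formation between 4-hydroxypyranones, aldehydes and cyclic 1,3-diones; new is that the alkylidene-pyrandione is generated by C–C bond formation at its γ-carbon rather than by condensation. The step closes no ring (carbocycle and pyranone are bought, the acetonide is a temporary ring); it forms the CH2–CH(O) bond and the CH(pyranone)–C(dione) bond. The new oxygen-bearing stereocentre (dioxolane C4) is controlled by the hexyl group on the adjacent C5 of the nearly planar five-membered cation, the nucleophile entering anti to it to give the 4,5-trans (4S,5S) dioxolane, i.e. the threo diol; the new methine carbon is formed without control, which is tolerated because step 7 corrects it. The step needs site selectivity for the vinyl terminus over the pyranone oxygen and ring carbons, secured by O-silylation and the substituted C3, and it needs the cation to be consumed before the dione enters, secured by the order of addition at −78 °C.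

**Step 7**
Reactants: 12 3-{(1RS)-2-[(4S,5S)-5-hexyl-2,2-dimethyl-1,3-dioxolan-4-yl]-1-(2-hydroxy-6-oxocyclohex-1-en-1-yl)ethyl}-4-hydroxy-6-methyl-2H-pyran-2-one
Product: 13 deoxytrichopsistide B (the target with CH2 in place of the carbocyclic CHOH)
Conditions: 1 M aq. HCl/THF (1:4), 40 °C
Reagents that add atoms: none
Why: acetonide hydrolysis should free the threo diol, which bridges one dione carbonyl as the 6,8-dioxabicyclo[3.2.1]octane ketal (a brevicomin-type closure, hexyl exo, ketal configuration fixed by the bridge), after which the pyranone hydroxyl adds to the remaining ketone; the methine centre should equilibrate by retro-Michael/Michael addition so that the pyranone sits equatorial on the new tetrahydropyran, and the ring-fusion CH and hemiketal carbon should settle under thermodynamic control (hemiketal OH axial and hydrogen-bonded to a ketal oxygen).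

**Step 8**
Reactants: 13 deoxytrichopsistide B
Product: 16 Trichopsistide B, via dipotassium dianion 14 (not isolated), via open hydroxy ketone 15 (not isolated)
Conditions: KHMDS (2.3 equiv), THF, −78 °C; 2-(phenylsulfonyl)-3-phenyloxaziridine, −78 °C; AcOH, then rt
Reagents that add atoms: 2-(phenylsulfonyl)-3-phenyloxaziridine, O=S(=O)(N1OC1c1ccccc1)c1ccccc1
Why: base should open the hemiketal to the pyranoxide/ketone and deprotonate the ketone kinetically at its only α-CH2, and enolate hydroxylation by the N-sulfonyloxaziridine should occur along the axial trajectory on the convex face of the conformationally locked cis-fused ring (cis to the ring-fusion hydrogen), after which the hemiketal recloses on acidification.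

**Compound list**
1 | (S)-2-hydroxyoctanoic acid | CCCCCC[C@H](O)C(=O)O | starting material
2 | (5S)-5-hexyl-2,2-dimethyl-1,3-dioxolan-4-one | CCCCCC[C@@H]1OC(C)(C)OC1=O | intermediate
3 | diisobutylaluminium (5S)-5-hexyl-2,2-dimethyl-1,3-dioxolan-4-olate (aluminium lactolate) | CCCCCC[C@@H]1OC(C)(C)OC1O[Al](CC(C)C)CC(C)C | intermediate
4 | (5S)-5-hexyl-2,2-dimethyl-1,3-dioxolan-4-yl acetate (both C4 epimers) | CCCCCC[C@@H]1OC(C)(C)OC1OC(C)=O | intermediate
5 | 4-hydroxy-6-methyl-2H-pyran-2-one | Cc1cc(O)cc(=O)o1 | starting material
6 | 3-bromo-4-hydroxy-6-methyl-2H-pyran-2-one | Cc1cc(O)c(Br)c(=O)o1 | intermediate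
7 | 3-bromo-4-[(tert-butyldimethylsilyl)oxy]-6-methyl-2H-pyran-2-one | Cc1cc(O[Si](C)(C)C(C)(C)C)c(Br)c(=O)o1 | intermediate
8 | tributyl(vinyl)stannane | C=C[Sn](CCCC)(CCCC)CCCC | starting material
9 | 4-[(tert-butyldimethylsilyl)oxy]-3-ethenyl-6-methyl-2H-pyran-2-one | C=Cc1c(O[Si](C)(C)C(C)(C)C)cc(C)oc1=O | intermediate
10 | cyclohexane-1,3-dione | O=C1CCCC(=O)C1 | starting material
11 | 3-{2-[(4S,5S)-5-hexyl-2,2-dimethyl-1,3-dioxolan-4-yl]ethylidene}-6-methyl-2H-pyran-2,4(3H)-dione (alkene geometry not defined) | CCCCCC[C@@H]1OC(C)(C)O[C@H]1CC=C1C(=O)C=C(C)OC1=O | intermediate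
12 | 3-{(1RS)-2-[(4S,5S)-5-hexyl-2,2-dimethyl-1,3-dioxolan-4-yl]-1-(2-hydroxy-6-oxocyclohex-1-en-1-yl)ethyl}-4-hydroxy-6-methyl-2H-pyran-2-one | CCCCCC[C@@H]1OC(C)(C)O[C@H]1CC(C1=C(O)CCCC1=O)c1c(O)cc(C)oc1=O | intermediate
13 | deoxytrichopsistide B (target with CH2 in place of the carbocyclic CHOH; same configuration at the six remaining stereocentres) | CCCCCC[C@@H]1O[C@]23CCC[C@@]4(O)Oc5cc(C)oc(=O)c5[C@H](C[C@@H]1O2)[C@H]34 | intermediate
14 | dipotassium salt of the ring-opened form of 13 (ketone enolate toward the CH2, pyranone 4-oxide) | CCCCCC[C@@H]1O[C@]23CCC=C([O-])[C@@H]3[C@@H](C[C@@H]1O2)c1c([O-])cc(C)oc1=O.[K+].[K+] | intermediate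
15 | ring-opened α-hydroxy ketone tautomer of the target (free pyranone 4-OH) | CCCCCC[C@@H]1O[C@]23CC[C@@H](O)C(=O)[C@@H]3[C@@H](C[C@@H]1O2)c1c(O)cc(C)oc1=O | intermediate
16 | Trichopsistide B (hexyl exo on the dioxabicyclooctane; ring-fusion H, methine H and secondary OH on one face, hemiketal OH on the other) | CCCCCC[C@@H]1O[C@]23CC[C@@H](O)[C@@]4(O)Oc5cc(C)oc(=O)c5[C@H](C[C@@H]1O2)[C@H]34 | target

**Step count and risks**
Total steps: 8. Longest linear sequence: 6 (steps 3, 4, 5, 6, 7, 8 from compound 5).

Steps most likely to fail:

1. Step 6 (proposed new method). The dioxolanyl cation may be captured at oxygen, or the relay cation may lose a proton to the conjugated 3-alkenylpyranone or be trapped by a dioxolane oxygen before collapsing to 11; the anti selectivity at the dioxolane carbon may also be insufficient. The fallback uses known chemistry, sets out from 4 and comes back at 12. Acetate 4 is allylated with allyltrimethylsilane and BF3·OEt2 (Hosomi–Sakurai-type substitution, same anti preference) to (4S,5S)-5-hexyl-2,2-dimethyl-4-(prop-2-en-1-yl)-1,3-dioxolane F1. Ozonolysis with PPh3 work-up gives 2-[(4S,5S)-5-hexyl-2,2-dimethyl-1,3-dioxolan-4-yl]acetaldehyde F2. A three-component Knoevenagel–Michael reaction of F2 with 5 and 10 (ethylenediammonium diacetate, CH2Cl2, rt) then passes through the same alkylidene-pyrandione 11 to 12; homo-adducts are recycled because the Michael step is reversible.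

2. Step 7. The hemiketal may lose water toward the ring-fused enol ether, the closure may stop once only one diol oxygen is engaged, or the methine and ring-fusion centres may fail to equilibrate. The fallback carries the secondary oxygen through the closure, where it favours the hemiketal; it sets out from 4 and 9 and comes back at 16.
   - Commercial 3-ethoxycyclohex-2-en-1-one is hydroxylated through its kinetic lithium enolate with the enantiomer of (camphorsulfonyl)oxaziridine that delivers the R alcohol, (6R)-3-ethoxy-6-hydroxycyclohex-2-en-1-one F3.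
   - Silylation (TBSOTf, 2,6-lutidine) gives (6R)-6-[(tert-butyldimethylsilyl)oxy]-3-ethoxycyclohex-2-en-1-one F4, and mild aqueous acid hydrolysis of the enol ether gives (4R)-4-[(tert-butyldimethylsilyl)oxy]cyclohexane-1,3-dione F5.
   - F5 replaces 10 under the conditions of step 6 and should give the silyloxy adduct F6.
   - Aqueous HCl/THF should close F6 to the O-silyl ether of the target F7; the bulky silyloxy group should direct the diol to the remote carbonyl. HF·pyridine then gives 16.

3. Step 8. Deprotonation may occur at the pyranone methyl group or at the ring-fusion C–H (with β-elimination of a ketal oxygen) instead of the CH2, and facial selectivity of oxygen transfer may be incomplete. The fallback is a Rubottom oxidation on an isolated, neutral substrate; it sets out from 13 and comes back at 16 (through 15). TBSOTf/Et3N should convert 13 into the bis-silyl derivative of its open form (silyl enol ether toward the CH2 and silyl pyranyl ether) F8. Dimethyldioxirane in acetone at −40 °C should epoxidise the enol ether from the convex face and, after silyl migration, give the α-silyloxy ketone F9. HF·pyridine removes both silyl groups and the hemiketal closes to 16.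

**Further compounds**
F1 | step 6 | (4S,5S)-5-hexyl-2,2-dimethyl-4-(prop-2-en-1-yl)-1,3-dioxolane | CCCCCC[C@@H]1OC(C)(C)O[C@H]1CC=C
F2 | step 6 | 2-[(4S,5S)-5-hexyl-2,2-dimethyl-1,3-dioxolan-4-yl]acetaldehyde | CCCCCC[C@@H]1OC(C)(C)O[C@H]1CC=O
F3 | step 7 | (6R)-3-ethoxy-6-hydroxycyclohex-2-en-1-one | CCOC1=CC(=O)[C@H](O)CC1
F4 | step 7 | (6R)-6-[(tert-butyldimethylsilyl)oxy]-3-ethoxycyclohex-2-en-1-one | CCOC1=CC(=O)[C@H](O[Si](C)(C)C(C)(C)C)CC1
F5 | step 7 | (4R)-4-[(tert-butyldimethylsilyl)oxy]cyclohexane-1,3-dione | O=C1CC(=O)[C@H](O[Si](C)(C)C(C)(C)C)CC1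
F6 | step 7 | silyloxy analogue of adduct 12 (TBSO on the ring carbon next to the ketone carbonyl, R) | CCCCCC[C@@H]1OC(C)(C)O[C@H]1CC(C1=C(O)CC[C@@H](O[Si](C)(C)C(C)(C)C)C1=O)c1c(O)cc(C)oc1=O
F7 | step 7 | O-(tert-butyldimethylsilyl) ether of Trichopsistide B at the secondary hydroxyl | CCCCCC[C@@H]1O[C@]23CC[C@@H](O[Si](C)(C)C(C)(C)C)[C@@]4(O)Oc5cc(C)oc(=O)c5[C@H](C[C@@H]1O2)[C@H]34
F8 | step 8 | bis-TBS derivative of the open form of 13 (silyl enol ether and silyl pyranyl ether) | CCCCCC[C@@H]1O[C@]23CCC=C(O[Si](C)(C)C(C)(C)C)[C@@H]3[C@@H](C[C@@H]1O2)c1c(O[Si](C)(C)C(C)(C)C)cc(C)oc1=O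
F9 | step 8 | α-silyloxy ketone, bis-TBS derivative of 15 | CCCCCC[C@@H]1O[C@]23CC[C@@H](O[Si](C)(C)C(C)(C)C)C(=O)[C@@H]3[C@@H](C[C@@H]1O2)c1c(O[Si](C)(C)C(C)(C)C)cc(C)oc1=O
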